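The route rests on cutting the bond between the oxirane quaternary carbon and the benzene ring. This carbon hangs on the arene carbon ortho to the aryl ester oxygen and para to the ring methyl. It also carries two CH2–O arms. That is the pattern left when C6–H of 4-methoxy-3-methylphenol adds to the ketone carbon of a 3-oxygenated pyruvate. One Cu(OTf)2/bis(oxazoline)-catalysed operation makes the aryl–C bond, sets the only stereocentre and closes a benzofuran-2-one ring. The lactone carbonyl marks the future acyloxymethyl arm and the benzyloxymethyl group marks the future oxirane CH2. The precursors are the free phenol and ethyl 3-benzyloxypyruvate.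

Key step: step 4

Assumption: the sense of induction is taken from the square-planar chelate model established for pyruvate esters on Cu(OTf)2/tBu-box, which calls for the (R,R) ligand to reach (3S); both ligand antipodes are commercial, so a reversed sense would be corrected by exchanging the ligand only.

Design remark: the benzyl ether is kept because it leaves under neutral hydrogenolysis. Sulfonylation and ring closure share one flask, so the migration-prone diol monoester and its mesylate are never stored.

Step 1
Reactants: 1 O-benzyl-DL-serine
Product: 2 (±)-3-(benzyloxy)-2-hydroxypropanoic acid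
Conditions: NaNO2, 1 M aq H2SO4, 0 °C → rt
Reagents that add atoms: water, O
Why: Diazotisation of the primary α-amino acid and hydrolysis of the diazonium salt (deaminative hydroxylation) is the standard way from O-benzylserine to this hydroxy acid, the benzyl ether tolerates cold dilute acid, and the racemic carbinol centre does not matter because step 3 erases it.

Step 2
Reactants: 2 (±)-3-(benzyloxy)-2-hydroxypropanoic acid
Product: 3 ethyl (±)-3-(benzyloxy)-2-hydroxypropanoate
Conditions: EtOH, H2SO4 (cat.), reflux
Reagents that add atoms: ethanol, CCO
Why: Fischer esterification in a large excess of ethanol drives the equilibrium to the ethyl ester and outruns self-esterification of the hydroxy acid, while the benzyl ether is inert.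

Step 3
Reactants: 3 ethyl (±)-3-(benzyloxy)-2-hydroxypropanoate
Product: 4 ethyl 3-(benzyloxy)-2-oxopropanoate
Conditions: Dess–Martin periodinane, CH2Cl2, 0 °C → rt
Reagents that add atoms: none
Why: Dess–Martin oxidation turns a secondary α-hydroxy ester into the α-keto ester under neutral, water-free conditions that avoid enolisation and hydrate formation, and the product is dried azeotropically and used fresh.

Step 4
Reactants: 4 ethyl 3-(benzyloxy)-2-oxopropanoate; 5 4-methoxy-3-methylphenol
Product: 7 (3S)-3-[(benzyloxy)methyl]-3-hydroxy-5-methoxy-6-methyl-1-benzofuran-2(3H)-one, via open-chain hydroxy ester 6 (not isolated)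
Conditions: Cu(OTf)2 (10 mol%), (R,R)-tBu-box [2,2'-(propane-2,2-diyl)bis((4R)-4-tert-butyl-4,5-dihydrooxazole)] (11 mol%), 4 Å MS, CH2Cl2, Ar, 0 °C → rt; then p-TsOH·H2O (10 mol%), 40 °C
Reagents that add atoms: none
Why: Cu(OTf)2 and the ligand form a square-planar complex of divalent copper that binds 4 through its ketone and ester carbonyl oxygens, phenol 5 attacks the activated ketone carbon with C6 in an electrophilic aromatic substitution, and loss of the ring proton restores the arene and gives 6. The closest known reaction type is the enantioselective tandem Friedel–Crafts hydroxyalkylation/lactonisation of phenols with trifluoropyruvates and related activated α-keto esters under Cu(OTf)2/bis(oxazoline) catalysis, and here the α-benzyloxy group provides the inductive activation of the ketone. The benzofuran-2-one ring closes when the phenol oxygen adds to the ester carbonyl and ethanol leaves, a 5-exo-trig acyl substitution favoured by the fully substituted carbinol carbon and completed by the catalytic sulfonic acid. The one new stereocentre, C3, is controlled by the ligand: the tert-butyl groups of the (R,R) ligand cover the si face of the chelated ketone, the arene arrives on the re face, and since aryl ranks lowest the product is (3S). The step needs ortho regioselectivity and the substrate secures it, because the para position carries OMe, C2 is crowded between OH and CH3, C5 is activated by OMe alone, and C6 is activated by the ortho OH and the para CH3. Argon keeps the oxidisable phenol out of copper/air redox chemistry and the sieves keep 4 in its keto form.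

Step 5
Reactants: 7 (3S)-3-[(benzyloxy)methyl]-3-hydroxy-5-methoxy-6-methyl-1-benzofuran-2(3H)-one
Product: 8 (2R)-3-(benzyloxy)-2-(2-hydroxy-5-methoxy-4-methylphenyl)propane-1,2-diol
Conditions: LiBH4 (3 equiv), THF, 0 °C → rt; then H2O, pH 7 buffer
Reagents that add atoms: none
Why: In this borohydride ester reduction the aryl lactone, an activated phenolic ester, is opened to the hydroxy aldehyde and reduced on to the primary alcohol, while the benzyl ether, the aryl methyl ether and the fully substituted stereocentre stay untouched (the descriptor becomes R only because the ranking of the arms changes).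

Step 6
Reactants: 8 (2R)-3-(benzyloxy)-2-(2-hydroxy-5-methoxy-4-methylphenyl)propane-1,2-diol
Product: 9 (2S)-3-(benzyloxy)-2-hydroxy-2-[5-methoxy-4-methyl-2-(2-methylpropanoyloxy)phenyl]propyl 2-methylpropanoate
Conditions: i-PrCOCl (2.3 equiv), pyridine, DMAP (5 mol%), CH2Cl2, 0 °C
Reagents that add atoms: isobutyryl chloride, CC(C)C(=O)Cl
Why: Pyridine/DMAP-mediated O-acylation takes the phenol and the primary alcohol, whereas the tertiary benzylic hydroxyl, buried between the aryl ring and two CH2O arms, should stay free at 0 °C with only a small excess of acid chloride.

Step 7
Reactants: 9 (2S)-3-(benzyloxy)-2-hydroxy-2-[5-methoxy-4-methyl-2-(2-methylpropanoyloxy)phenyl]propyl 2-methylpropanoate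
Product: 10 (2S)-2,3-dihydroxy-2-[5-methoxy-4-methyl-2-(2-methylpropanoyloxy)phenyl]propyl 2-methylpropanoate
Conditions: H2 (1 atm), Pd/C (10 wt% Pd), EtOAc, rt; filtered, concentrated below 25 °C, used at once
Reagents that add atoms: none
Why: Catalytic hydrogenolysis cleaves the O-benzyl bond under neutral aprotic conditions that spare both esters and, without acid, the tertiary benzylic C–OH bond, and the crude diol goes straight into step 8 because a shift of the isobutyryl group between the two primary oxygens would exchange the arms and lower the enantiomeric purity.

Step 8
Reactants: 10 (2S)-2,3-dihydroxy-2-[5-methoxy-4-methyl-2-(2-methylpropanoyloxy)phenyl]propyl 2-methylpropanoate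
Product: 12 [(2S)-2-[5-methoxy-4-methyl-2-(2-methylpropanoyloxy)phenyl]oxiran-2-yl]methyl 2-methylpropanoate, via primary mesylate 11 (not isolated)
Conditions: MsCl (1.1 equiv), Et3N (1.5 equiv), CH2Cl2, −20 °C; then DBU (2 equiv), −20 °C → rt
Reagents that add atoms: methanesulfonyl chloride, CS(=O)(=O)Cl (its CH3SO2 group is held by 11 only and leaves again in the ring closure)
Why: Mesylation at −20 °C is fast and touches only the primary hydroxyl, and DBU then lets the tertiary oxygen displace the mesylate in a 3-exo-tet intramolecular Williamson-type closure that breaks no bond at the stereocentre, so the configuration set in step 4 is carried unchanged into the (S)-oxirane.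

Compound list
1 | O-benzyl-DL-serine | NC(COCc1ccccc1)C(=O)O | starting material
2 | (±)-3-(benzyloxy)-2-hydroxypropanoic acid | OC(COCc1ccccc1)C(=O)O | intermediate
3 | ethyl (±)-3-(benzyloxy)-2-hydroxypropanoate | CCOC(=O)C(O)COCc1ccccc1 | intermediate
4 | ethyl 3-(benzyloxy)-2-oxopropanoate | CCOC(=O)C(=O)COCc1ccccc1 | intermediate
5 | 4-methoxy-3-methylphenol | COc1ccc(O)cc1C | starting material
6 | ethyl (2S)-3-(benzyloxy)-2-hydroxy-2-(2-hydroxy-5-methoxy-4-methylphenyl)propanoate | COc1cc([C@@](O)(C(=O)OCC)COCc2ccccc2)c(O)cc1C | intermediate
7 | (3S)-3-[(benzyloxy)methyl]-3-hydroxy-5-methoxy-6-methyl-1-benzofuran-2(3H)-one | COc1cc2c(cc1C)OC(=O)[C@@]2(O)COCc3ccccc3 | intermediate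
8 | (2R)-3-(benzyloxy)-2-(2-hydroxy-5-methoxy-4-methylphenyl)propane-1,2-diol | COc1cc([C@@](O)(CO)COCc2ccccc2)c(O)cc1C | intermediate
9 | (2S)-3-(benzyloxy)-2-hydroxy-2-[5-methoxy-4-methyl-2-(2-methylpropanoyloxy)phenyl]propyl 2-methylpropanoate | COc1cc([C@@](O)(COC(=O)C(C)C)COCc2ccccc2)c(OC(=O)C(C)C)cc1C | intermediate
10 | (2S)-2,3-dihydroxy-2-[5-methoxy-4-methyl-2-(2-methylpropanoyloxy)phenyl]propyl 2-methylpropanoate | COc1cc([C@@](O)(COC(=O)C(C)C)CO)c(OC(=O)C(C)C)cc1C | intermediate
11 | (2R)-2-hydroxy-3-(methanesulfonyloxy)-2-[5-methoxy-4-methyl-2-(2-methylpropanoyloxy)phenyl]propyl 2-methylpropanoate | COc1cc([C@@](O)(COC(=O)C(C)C)COS(C)(=O)=O)c(OC(=O)C(C)C)cc1C | intermediate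
12 | [(2S)-2-[5-methoxy-4-methyl-2-(2-methylpropanoyloxy)phenyl]oxiran-2-yl]methyl 2-methylpropanoate | COc1cc([C@@]2(COC(=O)C(C)C)CO2)c(OC(=O)C(C)C)cc1C | target

Total step count: 8. Longest linear sequence: 8 steps (1 to 12); phenol 5 enters at step 4 without prior steps.

Steps most likely to fail

Step 4. What may go wrong:
- The addition may stall, because a benzyloxy-substituted keto ester is a weaker electrophile than the fluorinated keto esters on which this catalysis is usually run.
- The keto ester may enolise and condense with itself.
- The hydroquinone-type phenol may be oxidised by divalent copper.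
- The ether oxygen may compete with the ester carbonyl for the second site on copper, which would present the opposite ketone face and lower the facial selectivity.

The fallback moves stereocontrol from the catalyst to a covalently bound auxiliary and activates the nucleophile as a stoichiometric metal phenolate. It sets out from hydroxy acid 2. This is esterified with (+)-8-phenylmenthol (p-TsOH, toluene, water separator) to the 8-phenylmenthyl hydroxy ester F1 and oxidised with Dess–Martin periodinane to the 8-phenylmenthyl keto ester F2. Phenol 5 and TiCl4 in CH2Cl2 at −30 °C give the trichlorotitanium phenolate F3. F3 binds F2 through both carbonyl oxygens and delivers its ortho carbon C6 within the chelate, the known ortho-specific arylation of chiral pyruvate esters, to give the auxiliary-bound adduct F4. The phenyl ring of the auxiliary covers one ketone face, the minor diastereomer is removed by chromatography, and the other antipode of the auxiliary is available if the sense is reversed. LiAlH4 in THF then cleaves the auxiliary reductively, and the fallback comes back to the route at triol 8.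

Step 8. What may go wrong:
- The aryl isobutyryl group may be transferred to the tertiary alkoxide through a six-membered transition state, after which the freed phenoxide would close onto the sulfonate carbon.
- The tertiary benzylic position may be sulfonylated or may ionise.
- The acid-sensitive benzylic oxirane may open during purification, so amine-buffered silica is used.

The fallback uses neither a sulfonate nor an external base. It sets out from diol 10, which is cyclodehydrated with PPh3 and DIAD in toluene at 0 °C (Mitsunobu-type dehydration of a 1,2-diol). Both hydroxyl oxygens are tied up on phosphorus, so no free alkoxide faces the aryl ester. The primary C–O bond is the one that breaks, because the tertiary carbon cannot undergo backside displacement, so the configuration is retained. The fallback comes back directly at target 12 and makes no new compound.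

Step 7. What may go wrong:
- The isobutyryl group may migrate between the two primary oxygens, which erodes the enantiomeric purity.
- The aryl ester may migrate to the newly freed alcohol.
- The tertiary benzylic C–O bond may undergo hydrogenolysis.

The fallback removes the benzyl group while no ester can migrate and carries the leaving group through the reduction. It sets out from lactone 7. Hydrogenolysis (H2, Pd/C, EtOAc) gives the lactone diol F5, in which a shift of the only acyl group would need a four-membered ring. MsCl and Et3N at −20 °C give the lactone mesylate F6. Diisobutylaluminium hydride in CH2Cl2 (−78 °C → −20 °C) opens and reduces the lactone to the mesylate triol F7; the aluminium phenoxide and alkoxides are too weakly nucleophilic in the cold to displace the neopentyl-type sulfonate. Isobutyryl chloride and pyridine then acylate the phenol and the primary alcohol, and the fallback comes back to the route at mesylate 11, which is closed with DBU as in step 8.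

Further compounds
F1 | step 4 | (1S,2R,5S)-5-methyl-2-(2-phenylpropan-2-yl)cyclohexyl 3-(benzyloxy)-2-hydroxypropanoate (both carbinol epimers) | OC(COCc1ccccc1)C(=O)O[C@H]1C[C@@H](C)CC[C@@H]1C(C)(C)c1ccccc1
F2 | step 4 | (1S,2R,5S)-5-methyl-2-(2-phenylpropan-2-yl)cyclohexyl 3-(benzyloxy)-2-oxopropanoate | O=C(COCc1ccccc1)C(=O)O[C@H]1C[C@@H](C)CC[C@@H]1C(C)(C)c1ccccc1
F3 | step 4 | trichloro(4-methoxy-3-methylphenoxy)titanium | COc1ccc(O[Ti](Cl)(Cl)Cl)cc1C
F4 | step 4 | (1S,2R,5S)-5-methyl-2-(2-phenylpropan-2-yl)cyclohexyl (2S)-3-(benzyloxy)-2-hydroxy-2-(2-hydroxy-5-methoxy-4-methylphenyl)propanoate | COc1cc([C@@](O)(C(=O)O[C@H]2C[C@@H](C)CC[C@@H]2C(C)(C)c2ccccc2)COCc2ccccc2)c(O)cc1C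
F0 | step 8 | none | none
F5 | step 7 | (3S)-3-hydroxy-3-(hydroxymethyl)-5-methoxy-6-methyl-1-benzofuran-2(3H)-one | COc1cc2c(cc1C)OC(=O)[C@@]2(O)CO
F6 | step 7 | [(3S)-3-hydroxy-5-methoxy-6-methyl-2-oxo-2,3-dihydro-1-benzofuran-3-yl]methyl methanesulfonate | COc1cc2c(cc1C)OC(=O)[C@@]2(O)COS(C)(=O)=O
F7 | step 7 | (2R)-2,3-dihydroxy-2-(2-hydroxy-5-methoxy-4-methylphenyl)propyl methanesulfonate | COc1cc([C@@](O)(CO)COS(C)(=O)=O)c(O)cc1C
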